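**Plan**

- Retrosynthesis: the C1 side chain is cut at the ring C1–C(sp) bond (Sonogashira coupling, then hydrogenation), which leaves a triflate, i.e. a third oxygen, on C1 of the central ring.
- Feature: on the central benzene ring the benzyl-bearing carbons C2, C4 and C6 alternate with C1, C3 and C5, which carry oxygen (C3 OH, C5 OMe) or a group introduced through oxygen (C1). The ring is therefore a desymmetrized 1,3,5-trimethoxy-2,4,6-tribenzylbenzene; cutting C2–C3, C4–C5 and C6–C1 gives three copies of one ynol ether, ArCH2C≡COMe.
- Forward: benzylation of methoxyacetylide gives the ynol ether, and the head-to-tail (2+2+2) union of three of its molecules closes the only ring the route has to make. Two thiolate mono-demethylations, separated by O-isopropylation, distinguish the three methoxyls; triflation, alkynylation, hydrogenation and BCl3 dealkylation finish the synthesis.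
- Protecting groups: all phenols are carried as isopropyl ethers, which resist thiolate (benzyl ethers would not) and are cleaved by BCl3 without loss of methyl ethers.
- Stereochemistry: the target has no stereocenter and no stereogenic double bond, so nothing has to be set.

Key step: step 3

**Route**

Step 1
Reactants: 1 4-isopropoxybenzyl alcohol
Product: 2 4-isopropoxybenzyl chloride
Conditions: SOCl2 (1.2 equiv), cat. DMF, CH2Cl2, 0 °C → rt; used without storage
Reagents that add atoms: thionyl chloride, O=S(Cl)Cl
Why: Deoxychlorination of an electron-rich benzylic alcohol through its chlorosulfite is routine, and the aryl isopropyl ether should not be touched by the HCl released at this temperature.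

Step 2
Reactants: 3 chloroacetaldehyde dimethyl acetal; 2 4-isopropoxybenzyl chloride
Product: 5 1-isopropoxy-4-(3-methoxyprop-2-yn-1-yl)benzene, via sodium methoxyacetylide 4 (not isolated)
Conditions: 3, NaNH2 (3.0 equiv), liq. NH3, −33 °C; NH3 evaporated and replaced by THF; CuI (10 mol%), 2 (0.75 equiv), 0 °C → rt; cold water work-up, chromatography on Et3N-deactivated silica
Reagents that add atoms: none
Why: Amide-induced loss of methanol and HCl from the chloroacetal followed by deprotonation is the standard entry to alkali alkoxyacetylides, and copper-catalysed SN2 alkylation of a metal acetylide by a benzylic chloride is an established way to 3-arylpropynes.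

Step 3
Reactants: 5 1-isopropoxy-4-(3-methoxyprop-2-yn-1-yl)benzene (three molecules per molecule of product; the second and third are entered below as atom donors)
Product: 6 1,3,5-trimethoxy-2,4,6-tris(4-isopropoxybenzyl)benzene
Conditions: PdCl2(PhCN)2 (5 mol%), 2,6-di-tert-butylpyridine (10 mol%), 4 Å MS, toluene, 0 → 40 °C, slow addition of 5
Reagents that add atoms: ynol ether 5 (second and third molecule), COC#CCc1ccc(OC(C)C)cc1.COC#CCc1ccc(OC(C)C)cc1
Why: Proposed new method: divalent palladium should bind the first molecule of the ynol ether in a slipped, ketenium-like fashion, chloride adding to its oxygen-bearing carbon (ring C1) and palladium to its benzyl-bearing carbon (ring C2); this nucleophilic vinyl carbon then migrates to the oxygen-bearing carbon of a second and then a third coordinated molecule of 5, which forms C2–C3 and C4–C5 head to tail and leaves palladium on C6. The single new ring, the central benzene, closes by intramolecular syn-carbopalladation of the chloro enol ether terminus (C6 to C1, a 6-membered closure), and β-chloride elimination then aromatizes it and returns PdCl2, so that all atoms of three molecules of 5 end up in 6 and nothing is split off. The closest known reaction type is the PdCl2-catalysed cyclotrimerization of unsymmetrical internal alkynes to 1,3,5-patterned hexasubstituted benzenes, which has not been shown for internal ynol ethers. No stereocenter is created. The step needs head-to-tail regioselectivity (1,3,5 over 1,2,4) in all three unions, which the strong oxygen-induced polarization of each triple bond should secure and the mutual avoidance of the benzyl groups reinforces. The methyl ether (no β-hydrogen, hence no retro-ene route to a ketene), the sieves and the hindered pyridine are there to suppress the competing acid-induced hydration and oligomerization.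

Step 4
Reactants: 6 1,3,5-trimethoxy-2,4,6-tris(4-isopropoxybenzyl)benzene
Product: 7 3,5-dimethoxy-2,4,6-tris(4-isopropoxybenzyl)phenol
Conditions: NaSEt (3 equiv), DMF, 130 °C; then aq. HCl
Reagents that add atoms: none
Why: Thiolate SN2 demethylation of an aryl methyl ether should stop after one methyl because the phenoxide formed deactivates the ring as a leaving group, the three methoxyls are equivalent so only one product can form, and the secondary isopropyl ethers resist SN2 attack.

Step 5
Reactants: 7 3,5-dimethoxy-2,4,6-tris(4-isopropoxybenzyl)phenol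
Product: 8 1-isopropoxy-3,5-dimethoxy-2,4,6-tris(4-isopropoxybenzyl)benzene
Conditions: 2-bromopropane (5 equiv), Cs2CO3, DMF, 60 °C
Reagents that add atoms: 2-bromopropane, CC(C)Br
Why: Williamson etherification of the cesium phenoxide, with excess secondary bromide to offset E2 loss, should mask the future C3 hydroxyl with the same group as the outer phenols.

Step 6
Reactants: 8 1-isopropoxy-3,5-dimethoxy-2,4,6-tris(4-isopropoxybenzyl)benzene
Product: 9 3-isopropoxy-5-methoxy-2,4,6-tris(4-isopropoxybenzyl)phenol
Conditions: NaSEt (3 equiv), DMF, 130 °C; then aq. HCl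
Reagents that add atoms: none
Why: The same self-limiting thiolate SN2 demethylation applies, and the two remaining methoxyls are related by the mirror plane through the isopropoxy-bearing carbon, so either gives 9.

Step 7
Reactants: 9 3-isopropoxy-5-methoxy-2,4,6-tris(4-isopropoxybenzyl)phenol
Product: 10 3-isopropoxy-5-methoxy-2,4,6-tris(4-isopropoxybenzyl)phenyl trifluoromethanesulfonate
Conditions: Tf2O (1.3 equiv), pyridine, CH2Cl2, 0 °C
Reagents that add atoms: trifluoromethanesulfonic anhydride, O=S(=O)(OS(=O)(=O)C(F)(F)F)C(F)(F)F
Why: O-sulfonylation of the only free hydroxyl to the aryl triflate is standard, and the fully substituted central ring offers no site for C-sulfonylation.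

Step 8
Reactants: 10 3-isopropoxy-5-methoxy-2,4,6-tris(4-isopropoxybenzyl)phenyl trifluoromethanesulfonate; 11 3-ethynylanisole
Product: 12 1-isopropoxy-5-methoxy-3-[(3-methoxyphenyl)ethynyl]-2,4,6-tris(4-isopropoxybenzyl)benzene
Conditions: PdCl2(MeCN)2 (5 mol%), XPhos (15 mol%), Cs2CO3 (2.5 equiv), MeCN, 80 °C, slow addition of 11
Reagents that add atoms: none
Why: Copper-free Sonogashira coupling should work because zerovalent palladium carrying the bulky, electron-rich biarylphosphine inserts into hindered, electron-rich aryl sulfonates and the rod-like acetylide adds little steric demand at the doubly ortho-substituted carbon.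

Step 9
Reactants: 12 1-isopropoxy-5-methoxy-3-[(3-methoxyphenyl)ethynyl]-2,4,6-tris(4-isopropoxybenzyl)benzene
Product: 13 1-isopropoxy-5-methoxy-3-[2-(3-methoxyphenyl)ethyl]-2,4,6-tris(4-isopropoxybenzyl)benzene
Conditions: H2 (3 bar), 10% Pd/C, EtOAc, rt
Reagents that add atoms: none
Why: Heterogeneous catalytic hydrogenation should reduce the diarylalkyne to the 1,2-diarylethane, while aryl alkyl ethers and diarylmethane links are inert to these conditions.

Step 10
Reactants: 13 1-isopropoxy-5-methoxy-3-[2-(3-methoxyphenyl)ethyl]-2,4,6-tris(4-isopropoxybenzyl)benzene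
Product: 14 3-methoxy-5-[2-(3-methoxyphenyl)ethyl]-2,4,6-tris(4-hydroxybenzyl)phenol (CNP0285788.0)
Conditions: BCl3 (1 M in CH2Cl2, 6 equiv), CH2Cl2, −78 → 0 °C; then H2O
Reagents that add atoms: none
Why: Lewis-acid dealkylation with BCl3 cleaves aryl isopropyl ethers (the secondary alkyl leaves as 2-chloropropane) far faster than aryl methyl ethers that lack a chelating neighbour, so the four phenols should be released while both methoxyls stay.

**Compound list**

1 | 4-isopropoxybenzyl alcohol | CC(C)Oc1ccc(CO)cc1 | starting material
2 | 4-isopropoxybenzyl chloride | CC(C)Oc1ccc(CCl)cc1 | intermediate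
3 | chloroacetaldehyde dimethyl acetal (2-chloro-1,1-dimethoxyethane) | COC(CCl)OC | starting material
4 | sodium methoxyacetylide | COC#[C-].[Na+] | intermediate (not isolated)
5 | 1-isopropoxy-4-(3-methoxyprop-2-yn-1-yl)benzene | COC#CCc1ccc(OC(C)C)cc1 | intermediate
6 | 1,3,5-trimethoxy-2,4,6-tris(4-isopropoxybenzyl)benzene | COc1c(Cc2ccc(OC(C)C)cc2)c(OC)c(Cc2ccc(OC(C)C)cc2)c(OC)c1Cc1ccc(OC(C)C)cc1 | intermediate
7 | 3,5-dimethoxy-2,4,6-tris(4-isopropoxybenzyl)phenol | COc1c(Cc2ccc(OC(C)C)cc2)c(O)c(Cc2ccc(OC(C)C)cc2)c(OC)c1Cc1ccc(OC(C)C)cc1 | intermediate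
8 | 1-isopropoxy-3,5-dimethoxy-2,4,6-tris(4-isopropoxybenzyl)benzene | COc1c(Cc2ccc(OC(C)C)cc2)c(OC(C)C)c(Cc2ccc(OC(C)C)cc2)c(OC)c1Cc1ccc(OC(C)C)cc1 | intermediate
9 | 3-isopropoxy-5-methoxy-2,4,6-tris(4-isopropoxybenzyl)phenol | COc1c(Cc2ccc(OC(C)C)cc2)c(O)c(Cc2ccc(OC(C)C)cc2)c(OC(C)C)c1Cc1ccc(OC(C)C)cc1 | intermediate
10 | 3-isopropoxy-5-methoxy-2,4,6-tris(4-isopropoxybenzyl)phenyl trifluoromethanesulfonate | COc1c(Cc2ccc(OC(C)C)cc2)c(OS(=O)(=O)C(F)(F)F)c(Cc2ccc(OC(C)C)cc2)c(OC(C)C)c1Cc1ccc(OC(C)C)cc1 | intermediate
11 | 3-ethynylanisole (1-ethynyl-3-methoxybenzene) | C#Cc1cccc(OC)c1 | starting material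
12 | 1-isopropoxy-5-methoxy-3-[(3-methoxyphenyl)ethynyl]-2,4,6-tris(4-isopropoxybenzyl)benzene | COc1cccc(C#Cc2c(Cc3ccc(OC(C)C)cc3)c(OC(C)C)c(Cc3ccc(OC(C)C)cc3)c(OC)c2Cc2ccc(OC(C)C)cc2)c1 | intermediate
13 | 1-isopropoxy-5-methoxy-3-[2-(3-methoxyphenyl)ethyl]-2,4,6-tris(4-isopropoxybenzyl)benzene | COc1cccc(CCc2c(Cc3ccc(OC(C)C)cc3)c(OC(C)C)c(Cc3ccc(OC(C)C)cc3)c(OC)c2Cc2ccc(OC(C)C)cc2)c1 | intermediate
14 | 3-methoxy-5-[2-(3-methoxyphenyl)ethyl]-2,4,6-tris(4-hydroxybenzyl)phenol (CNP0285788.0) | COc1cccc(CCc2c(Cc3ccc(O)cc3)c(O)c(Cc3ccc(O)cc3)c(OC)c2Cc2ccc(O)cc2)c1 | target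

**Step count**

Total steps: 10. Longest linear sequence: 10 steps (1 → 14; 3 and 11 enter as side inputs).

**Steps most likely to fail**

1. Step 3 (new method). Acid- or metal-induced hydration and oligomerization of the ynol ether may outrun trimerization, or head-to-tail control may erode and give the 1,2,4-patterned isomer. The fallback uses known chemistry and sets out from chloride 2. Commercial 1,3,5-trimethoxybenzene would be iodinated three times (N-iodosuccinimide, cat. TFA, MeCN) to 1,3,5-triiodo-2,4,6-trimethoxybenzene F1. In parallel, 2 would be converted with zinc dust and LiCl in THF into (4-isopropoxybenzyl)zinc chloride F2. A threefold Negishi coupling of F1 with F2 (Pd(OAc)2, SPhos, THF, 60 °C) should then give 6, where the route is rejoined.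

2. Step 2. The benzylic chloride may be captured by the sodium methoxide formed alongside the acetylide, the product may isomerize from propargyl to allenyl under base, and the ynol ether may hydrate on work-up. The fallback sets out from sodium methoxyacetylide 4, generated as before, and chloride 2. Transmetalation of 4 with ZnCl2 in THF would give the non-basic (methoxyethynyl)zinc chloride F3 and tie the alkoxide up on zinc. A palladium-catalysed Negishi alkynyl–benzyl coupling of F3 with 2 (PdCl2(DPEphos), THF, rt) should then give 5, where the route is rejoined.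

3. Step 8. Oxidative addition into the doubly ortho-substituted, electron-rich triflate may be slow, so that base-induced S–O cleavage back to phenol 9 and oligomerization of the alkyne take over. The fallback sets out from triflate 10. Commercial 3-vinylanisole would be hydroborated with 9-BBN in THF to 9-[2-(3-methoxyphenyl)ethyl]-9-borabicyclo[3.3.1]nonane F4. A B-alkyl Suzuki–Miyaura coupling of F4 with 10 (Pd(OAc)2, SPhos, K3PO4, THF/H2O, 65 °C) should install the saturated chain directly and give 13, which bypasses 12 and step 9.

**Further compounds**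

F1 | step 3 | 1,3,5-triiodo-2,4,6-trimethoxybenzene | COc1c(I)c(OC)c(I)c(OC)c1I
F2 | step 3 | (4-isopropoxybenzyl)zinc chloride | CC(C)Oc1ccc(C[Zn]Cl)cc1
F3 | step 2 | (methoxyethynyl)zinc chloride | COC#C[Zn]Cl
F4 | step 8 | 9-[2-(3-methoxyphenyl)ethyl]-9-borabicyclo[3.3.1]nonane | COc1cccc(CCB2C3CCCC2CCC3)c1
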